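**Strategy.** The saturated ring B of the tetralin (C1, C2, C3, C4, C4a, C8a) is cut at C1–C2 and C3–C4. The four atoms that remain, C1, C8a, C4a and C4, are the cyclobutene ring of a 1-aryl-benzocyclobutene; C2 and C3 come from an enantiopure 5-menthyloxybutenolide. On heating, the benzocyclobutene opens to an o-quinodimethane that the butenolide captures on one face: one operation enlarges the four-membered ring by two carbons, forms both ring bonds and fixes C1 and C2 (1,2-cis) absolutely. The acetal carbon then serves as a masked aldehyde at C3, through which the cis ring fusion relaxes to 2,3-trans before reduction and O-methylation.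

Key step: step 2

Assumption: the racemic benzocyclobutene carboxylic acid and the menthyloxyfuranone are taken as purchased; the stereocentre of the acid is irrelevant because it is lost in the planar diene.

Step 1
Reactants: 1 3,4-dimethoxybicyclo[4.2.0]octa-1,3,5-triene-7-carboxylic acid (racemic); 2 4-iodo-1,2-dimethoxybenzene
Product: 3 7-(3,4-dimethoxyphenyl)-3,4-dimethoxybicyclo[4.2.0]octa-1,3,5-triene (racemic 1-aryl-benzocyclobutene)
Conditions: Ir[dF(CF3)ppy]2(dtbbpy)PF6 (1 mol %), NiCl2·glyme (10 mol %), dtbbpy (15 mol %), Cs2CO3 (1.5 equiv), DMF, blue LEDs, 25 °C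
Reagents that add atoms: none
Why: Metallaphotoredox decarboxylative arylation of a benzylic carboxylic acid: the cesium carboxylate is oxidized by the photoexcited iridium complex, loses CO2, and the benzocyclobutenyl radical is captured by the divalent aryl-nickel iodide formed from 2 and zerovalent nickel, reductive elimination forming the C(sp3)–C(sp2) bond at a temperature where the cyclobutene ring stays closed; no stereocontrol is needed.

Step 2
Reactants: 3 7-(3,4-dimethoxyphenyl)-3,4-dimethoxybicyclo[4.2.0]octa-1,3,5-triene; 4 (5R)-5-{[(1R,2S,5R)-5-methyl-2-(propan-2-yl)cyclohexyl]oxy}furan-2(5H)-one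
Product: 6 (3R,3aR,9S,9aS)-9-(3,4-dimethoxyphenyl)-6,7-dimethoxy-3-{[(1R,2S,5R)-5-methyl-2-(propan-2-yl)cyclohexyl]oxy}-3a,4,9,9a-tetrahydronaphtho[2,3-c]furan-1(3H)-one (cis-fused lactone acetal), via (E)-o-quinodimethane 5 (not isolated)
Conditions: 2.5 equiv of 4, BHT (5 mol %), degassed o-xylene, sealed tube, 130 °C
Reagents that add atoms: none
Why: Heating opens the cyclobutene ring of 3 by thermal conrotatory 4π-electrocyclic ring opening, the aryl group rotating outward for steric reasons so that the (E)-o-quinodimethane 5 is formed, and 5 is trapped by 4 in a [4+2] cycloaddition that restores the aromatic sextet (benzocyclobutene/o-quinodimethane Diels–Alder reaction; closest known types are the trapping of such dienes by maleic anhydride and the anti-selective cycloadditions of 5-alkoxyfuran-2(5H)-ones). Ring B is closed by intermolecular [4+2] cycloaddition, which forms C9–C9a and C3a–C4 and leaves the former four-membered ring enlarged by the two alkene carbons of 4; the lactone ring is not closed here but carried in from 4 and ends cis-fused because addition to the Z-alkene is suprafacial. Regiochemistry should follow the ortho rule: the unsubstituted CH2 terminus of 5 (largest HOMO coefficient, least hindered) bonds to the β-carbon of the butenolide, so the aryl-bearing carbon ends next to the carbonyl-bearing carbon. The endo transition state, with the lactone carbonyl under the diene, places the outward aryl at C9 cis to the carbonyl at C9a. The absolute configuration of C9, C9a and C3a is controlled by the acetal stereocentre C3 of 4, whose menthyloxy group shields one face of the flat five-membered ring so that 5 adds anti to it. The step needs outward torquoselectivity, ortho regioselectivity, endo selectivity and anti facial selectivity, and the excess of 4 should suppress dimerization of 5.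

Step 3
Reactants: 6 cis-fused lactone acetal
Product: 8 methyl (1S,2S,3S)-1-(3,4-dimethoxyphenyl)-3-formyl-6,7-dimethoxy-1,2,3,4-tetrahydronaphthalene-2-carboxylate, via cis-formyl ester 7 (not isolated)
Conditions: NaOMe (0.2 equiv), MeOH–THF, 0 °C to 20 °C; aqueous NH4Cl quench
Reagents that add atoms: methanol, CO
Why: Transesterification of the acyloxy acetal opens the lactone, the hemiacetal alkoxide expels menthoxide to unveil the aldehyde at C3, and base-catalysed epimerization through the aldehyde enolate should deliver the thermodynamically favoured 2,3-trans isomer (C2 and C3 substituents diequatorial, C1 aryl pseudoaxial), while the far less acidic ester centre C2 and C1 keep the configuration set in step 2.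

Step 4
Reactants: 8 methyl (1S,2S,3S)-1-(3,4-dimethoxyphenyl)-3-formyl-6,7-dimethoxy-1,2,3,4-tetrahydronaphthalene-2-carboxylate
Product: 9 [(1S,2S,3S)-1-(3,4-dimethoxyphenyl)-6,7-dimethoxy-1,2,3,4-tetrahydronaphthalene-2,3-diyl]dimethanol
Conditions: LiAlH4 (2.5 equiv), THF, 0 °C to 20 °C; aqueous potassium sodium tartrate work-up
Reagents that add atoms: none
Why: Hydride reduction of aldehyde and ester to the two primary alcohols; the aldehyde is reduced faster than it can enolize, so no stereocentre is at risk.

Step 5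
Reactants: 9 [(1S,2S,3S)-1-(3,4-dimethoxyphenyl)-6,7-dimethoxy-1,2,3,4-tetrahydronaphthalene-2,3-diyl]dimethanol
Product: 10 (1S,2S,3S)-1-(3,4-dimethoxyphenyl)-6,7-dimethoxy-2,3-bis(methoxymethyl)-1,2,3,4-tetrahydronaphthalene
Conditions: NaH (3 equiv), MeI (4 equiv), THF–DMF, 0 °C to 20 °C
Reagents that add atoms: iodomethane, CI
Why: Williamson ether synthesis on both primary alkoxides; no stereocentre is involved.

**Compound list**

1 | 3,4-dimethoxybicyclo[4.2.0]octa-1,3,5-triene-7-carboxylic acid (racemic) | COc1cc2CC(C(O)=O)c2cc1OC | starting material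
2 | 4-iodo-1,2-dimethoxybenzene | COc1ccc(I)cc1OC | starting material
3 | 7-(3,4-dimethoxyphenyl)-3,4-dimethoxybicyclo[4.2.0]octa-1,3,5-triene (racemic) | COc1ccc(cc1OC)C1Cc2cc(OC)c(OC)cc12 | intermediate
4 | (5R)-5-{[(1R,2S,5R)-5-methyl-2-(propan-2-yl)cyclohexyl]oxy}furan-2(5H)-one | O=C1C=C[C@H](O[C@@H]2C[C@H](C)CC[C@H]2C(C)C)O1 | starting material
5 | (E)-o-quinodimethane: 4-[(E)-(3,4-dimethoxy-6-methylidenecyclohexa-2,4-dien-1-ylidene)methyl]-1,2-dimethoxybenzene | C=C1C=C(OC)C(OC)=C/C1=C\c1ccc(OC)c(OC)c1 | intermediate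
6 | (3R,3aR,9S,9aS)-9-(3,4-dimethoxyphenyl)-6,7-dimethoxy-3-{[(1R,2S,5R)-5-methyl-2-(propan-2-yl)cyclohexyl]oxy}-3a,4,9,9a-tetrahydronaphtho[2,3-c]furan-1(3H)-one | COc1ccc(cc1OC)[C@H]1c2cc(OC)c(OC)cc2C[C@@H]2[C@H]1C(=O)O[C@H]2O[C@@H]1C[C@H](C)CC[C@H]1C(C)C | intermediate
7 | methyl (1S,2S,3R)-1-(3,4-dimethoxyphenyl)-3-formyl-6,7-dimethoxy-1,2,3,4-tetrahydronaphthalene-2-carboxylate (cis-formyl ester) | O=C[C@@H]1Cc2cc(OC)c(OC)cc2[C@H](c2ccc(OC)c(OC)c2)[C@@H]1C(=O)OC | intermediate
8 | methyl (1S,2S,3S)-1-(3,4-dimethoxyphenyl)-3-formyl-6,7-dimethoxy-1,2,3,4-tetrahydronaphthalene-2-carboxylate | O=C[C@H]1Cc2cc(OC)c(OC)cc2[C@H](c2ccc(OC)c(OC)c2)[C@@H]1C(=O)OC | intermediate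
9 | [(1S,2S,3S)-1-(3,4-dimethoxyphenyl)-6,7-dimethoxy-1,2,3,4-tetrahydronaphthalene-2,3-diyl]dimethanol | OC[C@H]1Cc2cc(OC)c(OC)cc2[C@H](c2ccc(OC)c(OC)c2)[C@@H]1CO | intermediate
10 | (1S,2S,3S)-1-(3,4-dimethoxyphenyl)-6,7-dimethoxy-2,3-bis(methoxymethyl)-1,2,3,4-tetrahydronaphthalene | COC[C@H]1Cc2cc(OC)c(OC)cc2[C@H](c2ccc(OC)c(OC)c2)[C@@H]1COC | target

**Total step count:** 5. **Longest linear sequence:** 5 steps (1 → 3 → 6 → 8 → 9 → 10).

**Steps most likely to fail**

Step 2 (key step). Capture of the diene by the β-substituted butenolide may be slower than dimerization of the diene, or endo and regiochemical control may be incomplete.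

Step 1. Protodecarboxylation or dimerization of the benzylic radical, and slow oxidative addition of the electron-rich aryl iodide, may outpace the cross-coupling. The fallback sets out from 1 and 2 and works without light. Acid 1 is converted into 1,3-dioxoisoindolin-2-yl 3,4-dimethoxybicyclo[4.2.0]octa-1,3,5-triene-7-carboxylate F1 (N-hydroxyphthalimide, N,N'-diisopropylcarbodiimide, DMAP cat., CH2Cl2). Iodide 2 is converted into (3,4-dimethoxyphenyl)zinc chloride F2 (iPrMgCl·LiCl, THF, −20 °C, then ZnCl2). The two are joined by decarboxylative Negishi coupling (NiCl2·glyme 20 mol %, dtbbpy 40 mol %, THF–DMF, 25 °C), which returns to 3.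

Step 3. Epimerization may not stop at C3 (slow enolization of the C2 ester toward the all-trans isomer), or the free aldehyde may undergo aldol self-condensation under methoxide. The fallback sets out from 6 and saponifies it instead (LiOH, THF–H2O, 0 °C to 20 °C). The lactone opens to (1S,2S,3R)-1-(3,4-dimethoxyphenyl)-3-formyl-6,7-dimethoxy-1,2,3,4-tetrahydronaphthalene-2-carboxylic acid F3 as its lithium salt, whose carboxylate blocks enolization at C2 while the aldehyde centre C3 equilibrates. Acidification (1 M HCl, pH 3) should give (1S,2S,3S)-1-(3,4-dimethoxyphenyl)-3-formyl-6,7-dimethoxy-1,2,3,4-tetrahydronaphthalene-2-carboxylic acid F4. LiAlH4 (THF, reflux) reduces acid and aldehyde, and the route is rejoined at diol 9.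

**Further compounds**

F1 | step 1 | 1,3-dioxoisoindolin-2-yl 3,4-dimethoxybicyclo[4.2.0]octa-1,3,5-triene-7-carboxylate | O=C(ON1C(=O)c2ccccc2C1=O)C1Cc2cc(OC)c(OC)cc12
F2 | step 1 | (3,4-dimethoxyphenyl)zinc chloride | COc1ccc([Zn]Cl)cc1OC
F3 | step 3 | (1S,2S,3R)-1-(3,4-dimethoxyphenyl)-3-formyl-6,7-dimethoxy-1,2,3,4-tetrahydronaphthalene-2-carboxylic acid | O=C[C@@H]1Cc2cc(OC)c(OC)cc2[C@H](c2ccc(OC)c(OC)c2)[C@@H]1C(O)=O
F4 | step 3 | (1S,2S,3S)-1-(3,4-dimethoxyphenyl)-3-formyl-6,7-dimethoxy-1,2,3,4-tetrahydronaphthalene-2-carboxylic acid | O=C[C@H]1Cc2cc(OC)c(OC)cc2[C@H](c2ccc(OC)c(OC)c2)[C@@H]1C(O)=O
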